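The readings are simulated with constants of no real substance, noise included.

The vessel holds 0.50 M of each substrate and 0.300 M of partner, so partner is the limiting reagent, and I follow the fraction of it left.

in all of them: left-handed substrate 0.50 M; right-handed substrate 0.50 M

|  | partner | precatalyst | remark |
|---|---|---|---|
| summer | 0.30 M | 5 mM | run made earlier |
| midnight | 0.30 M | 7.5 mM | run made earlier |
| autumn | 0.60 M | 10 mM | run made earlier |
| flask | 0.300 M | 10 mM |  |

| run | time / min | left-handed product / % | left-handed substrate / % |
|---|---|---|---|
| summer | 0.200 | 0.3 | 49.0 |
| summer | 0.333 | 1.3 | 48.2 |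
| summer | 0.417 | 2.4 | 48.3 |
| summer | 0.667 | 3.5 | 45.9 |
| summer | 1.00 | 5.6 | 43.8 |
| summer | 1.50 | 8.6 | 41.2 |
| summer | 2.50 | 12.9 | 37.4 |
| midnight | 0.167 | 0.9 | 49.0 |
| midnight | 0.333 | 2.6 | 47.9 |
| midnight | 0.667 | 5.1 | 45.0 |
| midnight | 1.00 | 7.6 | 42.8 |
| midnight | 1.33 | 10.2 | 40.7 |
| midnight | 2.00 | 13.2 | 37.5 |
| midnight | 2.50 | 15.1 | 35.8 |
| autumn | 0.200 | 3.9 | 46.2 |
| autumn | 0.333 | 6.4 | 43.2 |
| autumn | 0.667 | 13.1 | 36.3 |
| autumn | 1.33 | 21.3 | 28.5 |
| autumn | 2.50 | 28.2 | 21.8 |

(scatter of a reading: 0.3 percentage points)

- catalyst is single-handed; left-handed substrate and right-handed substrate are mirror images of each other, charged as a racemate, each of them at the stated concentration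

* factor on the rate of making left-handed product when 20 % of the left-handed substrate and right-handed substrate together are converted if precatalyst is charged twice over
* factor on the rate when 20 % of the left-handed substrate and right-handed substrate together are converted if precatalyst is charged at 50 mM instead

I assume that each substrate converted costs one partner, and that each precatalyst charged costs one more. At a fixed conversion the split between the hands then drops out, and one number remains, 30.0 %: the partner share left, which is the charge minus converted substrate minus precatalyst, over the charge. At 0.0200 M precatalyst it is 26.7 %, and at 50 mM it is 16.7 %.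

One number is not enough. Alone it gives factors below one, 0.890 and 0.557, yet midnight has made 7.6 % at 1.00 min where summer has made 5.6 %. I read from these an order in precatalyst of 0.753. Autumn tests this: taking the rate as proportional to partner, I expect 3.37 times summer's early rate, and the readings give 3.51. Multiplying the load factor by the change in share, I commit to 1.50 and 1.87.

The forecast differs from mine, with 1.45 and 2.3, reasoning that “At equal conversion the composition is the same”. The flask gives 1.40 and 1.61, both below my figures.

    partner + catalyst + left-handed substrate → catalyst + left-handed product (k = 3.20 M⁻² s⁻¹)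
    partner + catalyst + right-handed substrate → catalyst + right-handed product (k = 1.20 M⁻² s⁻¹)
    2 catalyst ⇌ resting dimer, settled at all times (K = 69.0 M⁻¹)
    partner + precatalyst → catalyst + spent reagent (k = 0.240 M⁻¹ s⁻¹)

This flask reads 30.9 % of its partner at 2.00 min, beside my 30.0 % for 2.05 min. In this flask the resting dimer holds 43.4 % of the catalyst at 2.00 min, and taking that tying-up away makes the rate at that conversion 1.73 times the actual one.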